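**Plan**
Numbering follows spiro[4.5]decane. C1 = CH–O‑isobutyryl, C3 = CH–isopropenyl, C5 = spiro carbon, then C6(CH3)=C7H–C8(=O)–C9H(OAc)–C10H(CH3).
Retrosynthesis cuts C9–O (enolate oxidation), then C8–C9 of the cyclohexenone (radical hydroacylation), then C10=CH2 (methylenation of an acetyl group). It then cuts C5–C6 (1,2‑alkenyl shift onto an epoxide) and finally the carbinol C–C bond (alkenyllithium + epoxy ketone).
Forward, the cyclopentane comes first by ring contraction of (S)‑limonene, both arms are then placed on C5, and the cyclohexenone is closed last.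
Enabling feature: in the six‑membered ring, C8(=O)–C9H2–C10H(CH3) is the anti‑Markovnikov hydroacylation pattern of an isopropenyl group on C5. C5 carries two C(CH3)= arms, and the C10–H bond lies on the ring face next to C4H2, the face not covered by C1 and its acyloxy group.
Stereochemistry: C3 comes from limonene, C1 from epoxidation anti to the C3 group, and C5 from the stereospecific anti semipinacol shift. C10 comes from H‑atom delivery to a planar radical, and C9 from enolate hydroxylation trans to the C10 methyl.

Key step: step 12

Remark: the carbinol carbon of 11 and the two acetal carbons of ozonide 2 are drawn without configuration because they lose it in the next event. Cyclopentane atoms are called C1–C5 as in the target throughout.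

**Step 1**
Reactants: 1 (S)-(−)-limonene
Product: 3 (S)-3-isopropenyl-6-oxoheptanal, via limonene ozonide 2 (not isolated)
Conditions: O3 (1.0 equiv, Sudan III end point), CH2Cl2, −78 °C; then Me2S, −78 °C to rt
Reagents that add atoms: ozone [O-][O+]=O
Why: Chemoselective ozonolysis, in which the electron-richer trisubstituted ring alkene is consumed before the 1,1-disubstituted isopropenyl group when ozone is limited to one equivalent, and the stereocentre (later C3) is not touched.

**Step 2**
Reactants: 3 (S)-3-isopropenyl-6-oxoheptanal
Product: 4 (R)-1-acetyl-4-isopropenylcyclopent-1-ene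
Conditions: KOH (dilute aq., cat.), Et2O–H2O, rt
Reagents that add atoms: none
Why: Intramolecular aldol condensation under hydroxide, where the aldehyde is the electrophile and the ketone CH2 enolate the nucleophile (5-enolexo closure), which should give the conjugated acetylcyclopentene and forms no stereocentre.

**Step 3**
Reactants: 4 (R)-1-acetyl-4-isopropenylcyclopent-1-ene
Product: 5 epoxy ketone (1-acetyl-3-isopropenyl-6-oxabicyclo[3.1.0]hexane, epoxide oxygen anti to the isopropenyl group)
Conditions: 30% H2O2, NaOH (cat.), MeOH, 0 °C
Reagents that add atoms: hydrogen peroxide OO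
Why: Weitz–Scheffer nucleophilic epoxidation touches only the enone, and hydroperoxide should add to C1 on the ring face anti to the C3 isopropenyl group, which fixes the C1–O configuration (the syn epoxide is removed by chromatography).

**Step 4**
Reactants: 6 but-2-yn-1-ol
Product: 8 (Z)-3-iodobut-2-en-1-ol, via cyclic alkenylalanate 7 (not isolated)
Conditions: Red-Al, THF, 0 °C to rt; then I2, −78 °C
Reagents that add atoms: iodine II
Why: Alkoxide-directed trans-hydroalumination of a propargylic alcohol places aluminium on C3 in a five-membered alanate, and iodinolysis with retention should give the Z iodide.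

**Step 5**
Reactants: 8 (Z)-3-iodobut-2-en-1-ol
Product: 9 (Z)-tert-butyl[(3-iodobut-2-en-1-yl)oxy]dimethylsilane
Conditions: TBSCl, imidazole, DMF, rt
Reagents that add atoms: tert-butyldimethylsilyl chloride CC(C)(C)[Si](C)(C)Cl
Why: Standard silylation of a primary alcohol masks the hydroxyl group for the organolithium and Lewis-acid steps.

**Step 6**
Reactants: 9 (Z)-tert-butyl[(3-iodobut-2-en-1-yl)oxy]dimethylsilane; 5 epoxy ketone
Product: 11 epoxy carbinol (tertiary alcohol on the former acetyl carbon, bearing CH3 and the (Z)-alkenyl group; epoxide unchanged), via alkenyllithium 10 (not isolated)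
Conditions: 9, t-BuLi (2.0 equiv), Et2O, −78 °C; then 5, −78 °C; aq. NH4Cl
Reagents that add atoms: none
Why: Lithium–iodine exchange with retention of alkene geometry and 1,2-addition to the ketone should outrun epoxide opening at −78 °C, and the new carbinol centre is of no consequence because it becomes a carbonyl carbon in step 7.

**Step 7**
Reactants: 11 epoxy carbinol
Product: 12 β-hydroxy ketone (C1–OH anti to isopropenyl; C5 bears acetyl syn to OH and the (Z)-4-(TBS-oxy)but-2-en-2-yl arm anti to OH)
Conditions: ZnBr2, CH2Cl2, 0 °C to rt
Reagents that add atoms: none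
Why: Semipinacol rearrangement of a 2,3-epoxy alcohol, in which the Lewis acid loosens the tertiary C5–O bond while the alkenyl group (better migrator than methyl, geometry retained) shifts from the carbinol carbon to C5 antiperiplanar to the leaving oxygen, so that C6 arrives anti to the C1 oxygen and the acetyl group ends syn to it.

**Step 8**
Reactants: 12 β-hydroxy ketone
Product: 13 isobutyrate ketone
Conditions: (i-PrCO)2O, DMAP (cat.), pyridine, 40 °C
Reagents that add atoms: isobutyric anhydride CC(C)C(=O)OC(=O)C(C)C
Why: DMAP-catalysed acylation installs the final C1 ester, blocks retro-aldol opening of the ring, and cannot eliminate because C5 is quaternary.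

**Step 9**
Reactants: 13 isobutyrate ketone
Product: 14 triene silyl ether (acetyl converted into an isopropenyl arm on C5)
Conditions: Zn, CH2Br2, TiCl4 (preformed Lombardo reagent), THF–CH2Cl2, 0 °C to rt
Reagents that add atoms: dibromomethane BrCBr
Why: Lombardo methylenation uses a non-basic gem-dimetallic reagent that should convert the hindered, enolisable methyl ketone in the presence of the ester and so avoids enolate-triggered acyl transfer.

**Step 10**
Reactants: 14 triene silyl ether
Product: 15 (Z)-allylic alcohol
Conditions: TBAF, THF, 0 °C
Reagents that add atoms: none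
Why: Fluoride desilylation frees the primary allylic alcohol, and the hindered isobutyrate should survive.

**Step 11**
Reactants: 15 (Z)-allylic alcohol
Product: 16 (Z)-enal
Conditions: activated MnO2, CH2Cl2, rt, dark
Reagents that add atoms: none
Why: Manganese dioxide oxidation is selective for the allylic alcohol and is neutral, so the alkenes and the ester are left alone.

**Step 12**
Reactants: 16 (Z)-enal
Product: 19 spiro enone (9-deoxy target), via acyl radical 17 (not isolated), via tertiary C10 radical 18 (not isolated)
Conditions: tert-dodecanethiol (30 mol %), AIBN (20 mol %, in portions), degassed toluene (0.01 M), 85 °C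
Reagents that add atoms: none
Why: Radical-chain intramolecular hydroacylation under polarity-reversal catalysis: the electrophilic thiyl radical abstracts the formyl hydrogen of 16, σ-acyl radical 17 adds to the CH2 terminus (C9) of the isopropenyl arm on C5, and tertiary radical 18 takes hydrogen from the thiol, which returns the chain carrier. The closest known reaction types are the thiol-catalysed cyclisation of alkenals to cyclic ketones and the 6-endo cyclisation of acyl radicals onto 1,1-disubstituted alkenes. The cyclohexenone (C5–C6–C7–C8–C9–C10) closes in the 6-endo-trig mode, because 5-exo attack at C10 would have to join two fully substituted carbons and any 5-exo radical can drain through a cyclopropyloxy (Dowd–Beckwith type) shift to the more stable 18. The one new stereocentre, C10, is set in the last event: in 18 the bulkier C1 branch sits pseudo-axial on C5 to avoid the C6 methyl group and its acyloxy group leans over C10, so the bulky thiol can reach the planar radical only from the C4H2 side and the methyl group is pushed cis to C1. The step is stereoconvergent, since Z and E enal interconvert at the stage of the α,β-unsaturated acyl radical (α-ketenyl radical form) while only the Z form can close, and the configuration at C10 depends on no earlier alkene geometry. It needs chemoselectivity between the two isopropenyl groups, which the substrate secures because only the C5 arm lies within reach of C8 (the C3 group could only give a bridged medium ring), and high dilution keeps intermolecular addition down.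

**Step 13**
Reactants: 19 spiro enone
Product: 21 9-hydroxy enone, via lithium dienolate 20 (not isolated)
Conditions: LiHMDS, THF, −78 °C; then 2-(phenylsulfonyl)-3-phenyloxaziridine, −78 °C; aq. NH4Cl
Reagents that add atoms: 2-(phenylsulfonyl)-3-phenyloxaziridine O=S(=O)(c1ccccc1)N1OC1c1ccccc1
Why: Kinetic α′-deprotonation of the enone and Davis hydroxylation, in which the oxidant (inert to isolated alkenes) should reach C9 from the face opposite to the C10 methyl group and the pseudo-axial C1 branch, giving the trans alcohol, which is also the more stable equatorial epimer.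

**Step 14**
Reactants: 21 9-hydroxy enone
Product: 22 target, (1R,3S,5R,9R,10S)-9-acetoxy-6,10-dimethyl-8-oxo-3-(prop-1-en-2-yl)spiro[4.5]dec-6-en-1-yl 2-methylpropanoate
Conditions: Ac2O, DMAP (cat.), pyridine, 0 °C to rt
Reagents that add atoms: acetic anhydride CC(=O)OC(C)=O
Why: Standard acetylation of the α-ketol, in which any base-induced equilibration at C9 can only favour the required trans-diequatorial arrangement.

**Compound list**
1 | (S)-(−)-limonene | CC1=CC[C@H](CC1)C(C)=C | starting material
2 | limonene 1,2-ozonide | CC12CC[C@@H](CC(OO1)O2)C(C)=C | intermediate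
3 | (S)-3-isopropenyl-6-oxoheptanal | O=CC[C@H](CCC(C)=O)C(C)=C | intermediate
4 | (R)-1-acetyl-4-isopropenylcyclopent-1-ene | C=C(C)[C@@H]1CC=C(C1)C(C)=O | intermediate
5 | epoxy ketone, epoxide anti to isopropenyl | C=C(C)[C@@H]1C[C@H]2O[C@]2(C1)C(C)=O | intermediate
6 | but-2-yn-1-ol | CC#CCO | starting material
7 | sodium cyclic alkenylalanate | CC1=CCO[Al-]1(OCCOC)OCCOC.[Na+] | intermediate
8 | (Z)-3-iodobut-2-en-1-ol | I/C(C)=C\CO | intermediate
9 | (Z)-3-iodobut-2-enyl TBS ether | I/C(C)=C\CO[Si](C)(C)C(C)(C)C | intermediate
10 | (Z)-alkenyllithium | [Li]/C(C)=C\CO[Si](C)(C)C(C)(C)C | intermediate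
11 | epoxy carbinol (carbinol centre undefined) | C=C(C)[C@@H]1C[C@H]2O[C@]2(C1)C(C)(O)/C(C)=C\CO[Si](C)(C)C(C)(C)C | intermediate
12 | β-hydroxy ketone (acetyl syn, alkenyl anti to C1–OH) | C=C(C)[C@@H]1C[C@@H](O)[C@](C1)(C(C)=O)/C(C)=C\CO[Si](C)(C)C(C)(C)C | intermediate
13 | isobutyrate ketone | C=C(C)[C@@H]1C[C@@H](OC(=O)C(C)C)[C@](C1)(C(C)=O)/C(C)=C\CO[Si](C)(C)C(C)(C)C | intermediate
14 | triene silyl ether | C=C(C)[C@@H]1C[C@@H](OC(=O)C(C)C)[C@](C1)(C(C)=C)/C(C)=C\CO[Si](C)(C)C(C)(C)C | intermediate
15 | (Z)-allylic alcohol | C=C(C)[C@@H]1C[C@@H](OC(=O)C(C)C)[C@](C1)(C(C)=C)/C(C)=C\CO | intermediate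
16 | (Z)-enal | C=C(C)[C@@H]1C[C@@H](OC(=O)C(C)C)[C@](C1)(C(C)=C)/C(C)=C\C=O | intermediate
17 | acyl radical at C8 | C=C(C)[C@@H]1C[C@@H](OC(=O)C(C)C)[C@](C1)(C(C)=C)/C(C)=C\[C]=O | intermediate
18 | tertiary radical at C10 | C=C(C)[C@@H]1C[C@@H](OC(=O)C(C)C)[C@@]2(C1)C(C)=CC(=O)C[C]2C | intermediate
19 | spiro enone (9-deoxy target) | C=C(C)[C@@H]1C[C@@H](OC(=O)C(C)C)[C@@]2(C1)C(C)=CC(=O)C[C@H]2C | intermediate
20 | lithium cross-conjugated dienolate | C=C(C)[C@@H]1C[C@@H](OC(=O)C(C)C)[C@@]2(C1)C(C)=CC([O-])=C[C@H]2C.[Li+] | intermediate
21 | 9-hydroxy enone | C=C(C)[C@@H]1C[C@@H](OC(=O)C(C)C)[C@@]2(C1)C(C)=CC(=O)[C@H](O)[C@H]2C | intermediate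
22 | target | C=C(C)[C@@H]1C[C@@H](OC(=O)C(C)C)[C@@]2(C1)C(C)=CC(=O)[C@H](OC(C)=O)[C@H]2C | target

**Totals**
Total steps: 14. Longest linear sequence: 12 (steps 1–3 and 6–14).

**Steps most likely to fail**

*Step 12.* The chain may stall because abstraction of the formyl hydrogen of a conjugated aldehyde is slow. Thiol addition to the 1,1-disubstituted alkenes or simple geometric drift of the enal could then take over. The fallback is polar and sets out from 16.
- A Me2AlCl-promoted type II carbonyl-ene cyclisation (CH2Cl2, −78 °C) joins C8 to C9 and should give the 8-hydroxy-10-methylene spirocycle F1.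
- Dess–Martin oxidation gives the β,γ-unsaturated ketone F2, and DBU moves the exocyclic alkene into conjugation to give the cross-conjugated dienone F3, in which C5 is no longer stereogenic.
- Conjugate reduction with a bulky bisphosphine–copper hydride catalyst and PMHS should attack the arm syn to the acyloxy group from the C4H2 side. This is the only quadrant covered neither by the ester nor by the C3 isopropenyl group. Hydrolysis of the silyl enol ether brings the route back to 19.

*Step 7.* Ionisation of the tertiary allylic carbinol, or participation of the silyl ether oxygen in the epoxide opening, may outrun the 1,2-shift. The fallback sets out from 11.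
- The carbinol is capped (TMSCl, imidazole) to give the bis-silyl ether F4.
- F4 is rearranged with stoichiometric TiCl4 in CH2Cl2 at −78 °C. Here the silyloxy group can only push and cannot leave, and the oxocarbenium ion formed by the shift loses its silyl group.
- Work-up brings the route back to 12.

*Step 3.* Facial selectivity may be poor because the directing isopropenyl group is remote from C1. The fallback sets out from 4 and replaces substrate control by reagent control.
- Corey–Bakshi–Shibata reduction with (S)-Me-CBS and BH3·SMe2 gives the (R)-allylic alcohol F5.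
- Hydroxyl-directed epoxidation (VO(acac)2, t-BuOOH) is governed by A(1,2) strain with C4 and spares the isopropenyl group. It should place the oxygen on the required face to give the epoxy alcohol F6.
- Dess–Martin oxidation brings the route back to 5.

**Further compounds**
F1 | step 12 | 8-hydroxy-10-methylene spirocycle (C8 undefined) | C=C(C)[C@@H]1C[C@@H](OC(=O)C(C)C)[C@@]2(C1)C(C)=CC(O)CC2=C
F2 | step 12 | 10-methylene-8-ketone | C=C(C)[C@@H]1C[C@@H](OC(=O)C(C)C)[C@@]2(C1)C(C)=CC(=O)CC2=C
F3 | step 12 | 6,10-dimethylspiro[4.5]deca-6,9-dien-8-one isobutyrate | C=C(C)[C@@H]1C[C@@H](OC(=O)C(C)C)C2(C1)C(C)=CC(=O)C=C2C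
F4 | step 7 | trimethylsilyl ether of epoxy carbinol 11 | C=C(C)[C@@H]1C[C@H]2O[C@]2(C1)C(C)(O[Si](C)(C)C)/C(C)=C\CO[Si](C)(C)C(C)(C)C
F5 | step 3 | (R)-1-[(R)-4-isopropenylcyclopent-1-enyl]ethanol | C=C(C)[C@@H]1CC=C(C1)[C@@H](C)O
F6 | step 3 | epoxy alcohol, epoxide anti to isopropenyl | C=C(C)[C@@H]1C[C@H]2O[C@]2(C1)[C@@H](C)O
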